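**Retrosynthetic overview**

- The target is a 2‑hydroxy‑4‑methoxybenzophenone. The C7–aryl bond is made last, from a ring A Weinreb amide and 4‑(benzyloxy)phenylmagnesium bromide, and all benzyl ethers are removed at the end.
- The strategy rests on ring A (C1 OMe, C2 H, C3 OH, C4 bearing the ketone carbon C7, C5 H, C6 bearing the arylpropyl chain). This ring is the dehydrogenated form of a 4,6‑disubstituted cyclohexane‑1,3‑dione that carries C7 as an ester.
- The dione is cut at C4–C5 (Michael) and C2–C3 (Claisen) into dimethyl malonate and an α‑methylidene methyl ketone. Ring A is the only ring formed; the two other benzene rings are bought.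
- After dehydrogenation, the C3 hydroxyl is hydrogen‑bonded to the ester, so only the C1 hydroxyl is methylated.
- The enone comes from methyl acetoacetate and the arylpropyl bromide by alkylation, saponification and decarboxylative Mannich methylenation.

Key step: step 6

Remark: all β‑dicarbonyl intermediates are racemic or mixtures of epimers and enol tautomers and are drawn in the keto form; the target is achiral, so none of these centres has to be controlled.

**Route**

Step 1
Reactants: 1 3‑(4‑hydroxyphenyl)propan‑1‑ol
Product: 2 3‑[4‑(benzyloxy)phenyl]propan‑1‑ol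
Conditions: BnBr, K2CO3, acetone, reflux
Reagents that add atoms: benzyl bromide, BrCc1ccccc1
Why: Williamson ether synthesis; K2CO3 deprotonates only the phenol, so benzylation should occur on the phenolic oxygen and leave the primary alcohol free.

Step 2
Reactants: 2 3‑[4‑(benzyloxy)phenyl]propan‑1‑ol
Product: 3 1‑(benzyloxy)‑4‑(3‑bromopropyl)benzene
Conditions: CBr4, PPh3, CH2Cl2, 0 °C to rt
Reagents that add atoms: carbon tetrabromide, BrC(Br)(Br)Br
Why: Appel reaction; the alkoxyphosphonium ion of the primary alcohol is displaced by bromide in an SN2 step under neutral conditions that the benzyl ether tolerates.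

Step 3
Reactants: 3 1‑(benzyloxy)‑4‑(3‑bromopropyl)benzene; 4 methyl acetoacetate
Product: 5 methyl 2‑acetyl‑5‑[4‑(benzyloxy)phenyl]pentanoate (racemic)
Conditions: NaH, THF/DMF, 0 °C; then 3, NaI (cat.), 60 °C
Reagents that add atoms: none
Why: Acetoacetic ester alkylation; the sodium enolate of 4 (used in excess to limit dialkylation) is C‑alkylated by the primary halide, and the new α‑stereocentre is racemic and disappears in step 5.

Step 4
Reactants: 5 methyl 2‑acetyl‑5‑[4‑(benzyloxy)phenyl]pentanoate
Product: 6 2‑acetyl‑5‑[4‑(benzyloxy)phenyl]pentanoic acid (racemic, used at once)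
Conditions: KOH (aq, 1 M), THF/CH3OH, 0 °C to rt; then HCl (aq, 1 M), 0 °C
Reagents that add atoms: potassium hydroxide, [K+].[OH-]
Why: Ester saponification with cold dilute hydroxide followed by cold acidification should give the β‑keto acid without retro‑Claisen cleavage or premature decarboxylation.

Step 5
Reactants: 6 2‑acetyl‑5‑[4‑(benzyloxy)phenyl]pentanoic acid
Product: 8 6‑[4‑(benzyloxy)phenyl]‑3‑methylidenehexan‑2‑one, via Mannich base acid 7 (not isolated)
Conditions: Et2NH, HCHO (37% aq), THF, 0 °C to rt; then CH3CO2H, CH3CO2Na, 60 °C, BHT (trace)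
Reagents that add atoms: formaldehyde, C=O
Why: Decarboxylative Mannich methylenation; the enol of 6 is aminomethylated at the doubly activated α‑carbon, and 7 then fragments with loss of CO2 and diethylamine, which places the methylidene group only on the carbon that carried the carboxyl group.

Step 6
Reactants: 8 6‑[4‑(benzyloxy)phenyl]‑3‑methylidenehexan‑2‑one; 9 dimethyl malonate
Product: 11 methyl 5‑{3‑[4‑(benzyloxy)phenyl]propyl}‑2,4‑dioxocyclohexane‑1‑carboxylate (racemic mixture of epimers), via Michael adduct 10 (not isolated)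
Conditions: NaOCH3 (1.3 equiv), 9 (1.2 equiv), CH3OH, slow addition of 8 at 0 °C to rt, then reflux; HCl (aq), 0 °C
Reagents that add atoms: none
Why: Sodium dimethyl malonate adds in a Michael fashion to the unsubstituted methylidene carbon of 8 (bond C4–C5) to give 10, whose methyl ketone enolate (C2) then attacks one malonate ester carbonyl (C3) in a Claisen (Dieckmann‑type) acyl substitution that expels methoxide. The closest known reaction type is the malonate–enone annulation to cyclohexane‑1,3‑diones, as in the preparation of dimedone and of alkyl dihydroresorcylates. Ring A closes in a 6‑exo‑trig mode, and deprotonation of the acidic 1,3‑dione by methoxide makes the closure irreversible. The two new stereocentres (C4 and C6) are not controlled and need not be, since both are epimerizable and become sp2 carbons in step 7. The step needs 1,4‑ over 1,2‑addition, which the soft malonate anion and the unhindered terminal CH2 secure, and closure from the methyl carbon only, which ring size secures because the other α‑carbon (C6) could only close a four‑membered ring. Slow addition of 8 to an excess of the malonate anion should suppress a second Michael addition and anionic oligomerization of the enone.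

Step 7
Reactants: 11 methyl 5‑{3‑[4‑(benzyloxy)phenyl]propyl}‑2,4‑dioxocyclohexane‑1‑carboxylate
Product: 12 methyl 5‑{3‑[4‑(benzyloxy)phenyl]propyl}‑2,4‑dihydroxybenzoate
Conditions: DDQ (1.1 equiv), 1,4‑dioxane, reflux
Reagents that add atoms: none
Why: DDQ dehydrogenation; hydride abstraction from C5, allylic to the C3=C4 enol of the β‑keto ester, and proton loss give a cyclohexadienone that tautomerizes irreversibly to the resorcylate, erasing both ring stereocentres while the benzyl ether and ester are inert.

Step 8
Reactants: 12 methyl 5‑{3‑[4‑(benzyloxy)phenyl]propyl}‑2,4‑dihydroxybenzoate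
Product: 13 methyl 5‑{3‑[4‑(benzyloxy)phenyl]propyl}‑2‑hydroxy‑4‑methoxybenzoate
Conditions: CH3I (1.1 equiv), K2CO3 (1.1 equiv), acetone, rt to 40 °C
Reagents that add atoms: iodomethane, CI
Why: Selective Williamson O‑methylation; the C1 hydroxyl para to the ester is the more acidic and is free, whereas the C3 hydroxyl is held in a hydrogen bond to the ester carbonyl and should stay unalkylated with one equivalent of base.

Step 9
Reactants: 13 methyl 5‑{3‑[4‑(benzyloxy)phenyl]propyl}‑2‑hydroxy‑4‑methoxybenzoate
Product: 14 methyl 2‑(benzyloxy)‑5‑{3‑[4‑(benzyloxy)phenyl]propyl}‑4‑methoxybenzoate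
Conditions: BnBr, K2CO3, DMF, 60 °C
Reagents that add atoms: benzyl bromide, BrCc1ccccc1
Why: Williamson benzylation of the chelated phenol under more forcing conditions (DMF, heat) masks the acidic C3 hydroxyl so that the two organomagnesium steps run on a neutral substrate.

Step 10
Reactants: 14 methyl 2‑(benzyloxy)‑5‑{3‑[4‑(benzyloxy)phenyl]propyl}‑4‑methoxybenzoate
Product: 15 2‑(benzyloxy)‑5‑{3‑[4‑(benzyloxy)phenyl]propyl}‑N,4‑dimethoxy‑N‑methylbenzamide
Conditions: CH3NHOCH3·HCl, (CH3)2CHMgCl, THF, −20 to 0 °C; NH4Cl (aq)
Reagents that add atoms: N,O‑dimethylhydroxylamine hydrochloride, CNOC.Cl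
Why: Weinreb amide formation from an ester by the chloromagnesium amide of N,O‑dimethylhydroxylamine; aminolysis of the ester is faster than any addition of the hindered (CH3)2CHMgCl, and the ethers are inert.

Step 11
Reactants: 15 2‑(benzyloxy)‑5‑{3‑[4‑(benzyloxy)phenyl]propyl}‑N,4‑dimethoxy‑N‑methylbenzamide; 16 1‑bromo‑4‑(benzyloxy)benzene
Product: 18 [2‑(benzyloxy)‑5‑{3‑[4‑(benzyloxy)phenyl]propyl}‑4‑methoxyphenyl][4‑(benzyloxy)phenyl]methanone, via arylmagnesium bromide 17 (not isolated)
Conditions: 16, Mg, I2 (cat.), THF, reflux; then 15, THF, 0 °C to rt; HCl (aq, 1 M)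
Reagents that add atoms: none
Why: Weinreb ketone synthesis; the Grignard reagent 17 adds once at C7 because the magnesium‑chelated tetrahedral intermediate survives until acidic work‑up, so the diaryl ketone should form without over‑addition.

Step 12
Reactants: 18 [2‑(benzyloxy)‑5‑{3‑[4‑(benzyloxy)phenyl]propyl}‑4‑methoxyphenyl][4‑(benzyloxy)phenyl]methanone
Product: 19 {2‑hydroxy‑5‑[3‑(4‑hydroxyphenyl)propyl]‑4‑methoxyphenyl}(4‑hydroxyphenyl)methanone (CNP0209225.0)
Conditions: H2 (1 atm), Pd/C (10 wt %), EtOAc, rt, stopped after uptake of three equivalents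
Reagents that add atoms: none
Why: Catalytic hydrogenolysis of the three benzyl aryl ethers is faster than reduction of the electron‑rich diaryl ketone at atmospheric pressure in EtOAc, and the methyl ether is untouched.

**Compound list**

1 | 3‑(4‑hydroxyphenyl)propan‑1‑ol | OCCCc1ccc(O)cc1 | starting material
2 | 3‑[4‑(benzyloxy)phenyl]propan‑1‑ol | OCCCc1ccc(OCc2ccccc2)cc1 | intermediate
3 | 1‑(benzyloxy)‑4‑(3‑bromopropyl)benzene | BrCCCc1ccc(OCc2ccccc2)cc1 | intermediate
4 | methyl acetoacetate | COC(=O)CC(C)=O | starting material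
5 | methyl 2‑acetyl‑5‑[4‑(benzyloxy)phenyl]pentanoate (racemic) | COC(=O)C(CCCc1ccc(OCc2ccccc2)cc1)C(C)=O | intermediate
6 | 2‑acetyl‑5‑[4‑(benzyloxy)phenyl]pentanoic acid (racemic) | CC(=O)C(CCCc1ccc(OCc2ccccc2)cc1)C(=O)O | intermediate
7 | 2‑acetyl‑5‑[4‑(benzyloxy)phenyl]‑2‑[(diethylamino)methyl]pentanoic acid (racemic, not isolated) | CCN(CC)CC(CCCc1ccc(OCc2ccccc2)cc1)(C(C)=O)C(=O)O | intermediate
8 | 6‑[4‑(benzyloxy)phenyl]‑3‑methylidenehexan‑2‑one | CC(=O)C(=C)CCCc1ccc(OCc2ccccc2)cc1 | intermediate
9 | dimethyl malonate | COC(=O)CC(=O)OC | starting material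
10 | dimethyl 2‑{2‑acetyl‑5‑[4‑(benzyloxy)phenyl]pentyl}propanedioate (racemic, not isolated) | COC(=O)C(CC(CCCc1ccc(OCc2ccccc2)cc1)C(C)=O)C(=O)OC | intermediate
11 | methyl 5‑{3‑[4‑(benzyloxy)phenyl]propyl}‑2,4‑dioxocyclohexane‑1‑carboxylate (racemic, mixture of epimers) | COC(=O)C1CC(CCCc2ccc(OCc3ccccc3)cc2)C(=O)CC1=O | intermediate
12 | methyl 5‑{3‑[4‑(benzyloxy)phenyl]propyl}‑2,4‑dihydroxybenzoate | COC(=O)c1cc(CCCc2ccc(OCc3ccccc3)cc2)c(O)cc1O | intermediate
13 | methyl 5‑{3‑[4‑(benzyloxy)phenyl]propyl}‑2‑hydroxy‑4‑methoxybenzoate | COC(=O)c1cc(CCCc2ccc(OCc3ccccc3)cc2)c(OC)cc1O | intermediate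
14 | methyl 2‑(benzyloxy)‑5‑{3‑[4‑(benzyloxy)phenyl]propyl}‑4‑methoxybenzoate | COC(=O)c1cc(CCCc2ccc(OCc3ccccc3)cc2)c(OC)cc1OCc1ccccc1 | intermediate
15 | 2‑(benzyloxy)‑5‑{3‑[4‑(benzyloxy)phenyl]propyl}‑N,4‑dimethoxy‑N‑methylbenzamide | COc1cc(OCc2ccccc2)c(cc1CCCc1ccc(OCc2ccccc2)cc1)C(=O)N(C)OC | intermediate
16 | 1‑bromo‑4‑(benzyloxy)benzene | Brc1ccc(OCc2ccccc2)cc1 | starting material
17 | [4‑(benzyloxy)phenyl]magnesium bromide (not isolated) | Br[Mg]c1ccc(OCc2ccccc2)cc1 | intermediate
18 | [2‑(benzyloxy)‑5‑{3‑[4‑(benzyloxy)phenyl]propyl}‑4‑methoxyphenyl][4‑(benzyloxy)phenyl]methanone | COc1cc(OCc2ccccc2)c(cc1CCCc1ccc(OCc2ccccc2)cc1)C(=O)c1ccc(OCc2ccccc2)cc1 | intermediate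
19 | {2‑hydroxy‑5‑[3‑(4‑hydroxyphenyl)propyl]‑4‑methoxyphenyl}(4‑hydroxyphenyl)methanone | COc1cc(O)c(cc1CCCc1ccc(O)cc1)C(=O)c1ccc(O)cc1 | target

**Step count**

Total step count: 12. Longest linear sequence: 12 steps (1 to 19); the Grignard reagent 17 is made in the flask of step 11.

**Steps most likely to fail**

Step 6 (Michael–Claisen annulation). Under alkoxide the enone may oligomerize or take up a second equivalent of adduct anion, or the acyl substitution may stall at the open‑chain adduct. The fallback sets out from keto ester 5 and returns at dione 11, with the donor and acceptor roles exchanged. Treating 5 with LiN(Si(CH3)3)2 and paraformaldehyde in THF (deacetylative methylenation) should give methyl 5‑[4‑(benzyloxy)phenyl]‑2‑methylidenepentanoate F1. Methyl acetoacetate 4 is then added to F1 with NaOCH3 in refluxing methanol. The Michael adduct, dimethyl 2‑acetyl‑4‑{3‑[4‑(benzyloxy)phenyl]propyl}pentanedioate F2, should close by attack of the acetyl methyl carbon on the distal ester, as in the classical dihydroorsellinate annulation, and give the same dione 11 without handling the enone 8.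

Step 7 (dehydrogenation). The strongly nucleophilic dione enol may add to the quinone instead of transferring hydride, or oxidation may continue at the benzylic positions, so conversion to the arene may be incomplete or unclean. The fallback sets out from dione 11 and returns at resorcylate 12 by halogenation and elimination in place of hydride abstraction. One equivalent of Br2 in DMF at 0 °C should, after HBr‑mediated equilibration of the bromide first formed between the two carbonyl groups, give methyl 1‑bromo‑5‑{3‑[4‑(benzyloxy)phenyl]propyl}‑2,4‑dioxocyclohexane‑1‑carboxylate F3. Warming to 80 °C should then eliminate HBr across C4–C5 and tautomerize the product to 12. The bromine is limited to one equivalent so that none is left for the aromatic rings.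

Step 5 (decarboxylative methylenation). The β‑keto acid may simply decarboxylate before aminomethylation, or the α‑methylidene ketone may dimerize or polymerize during isolation. The fallback sets out from bromide 3 and returns at enone 8. Alkylation of the sodium salt of diethyl (2‑oxopropyl)phosphonate with 3 (NaH, DMF, NaI cat.) should give diethyl {6‑[4‑(benzyloxy)phenyl]‑2‑oxohexan‑3‑yl}phosphonate F4. A Horner–Wadsworth–Emmons reaction of F4 with aqueous HCHO and K2CO3 at rt should then deliver 8 under mild, nearly neutral conditions, with no free β‑keto acid involved.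

**Further compounds**

F1 | step 6 | methyl 5‑[4‑(benzyloxy)phenyl]‑2‑methylidenepentanoate | COC(=O)C(=C)CCCc1ccc(OCc2ccccc2)cc1
F2 | step 6 | dimethyl 2‑acetyl‑4‑{3‑[4‑(benzyloxy)phenyl]propyl}pentanedioate | COC(=O)C(CC(CCCc1ccc(OCc2ccccc2)cc1)C(=O)OC)C(C)=O
F3 | step 7 | methyl 1‑bromo‑5‑{3‑[4‑(benzyloxy)phenyl]propyl}‑2,4‑dioxocyclohexane‑1‑carboxylate | COC(=O)C1(Br)CC(CCCc2ccc(OCc3ccccc3)cc2)C(=O)CC1=O
F4 | step 5 | diethyl {6‑[4‑(benzyloxy)phenyl]‑2‑oxohexan‑3‑yl}phosphonate | CCOP(=O)(OCC)C(CCCc1ccc(OCc2ccccc2)cc1)C(C)=O
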